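**Retrosynthetic overview**
1. Ester C–O bond: target ⇒ caesium salt of (Z)-2-(hydroxymethyl)but-2-enoic acid 16 + primary tosylate 12 of the syn 1,3-diol. Carboxylate alkylation needs no protecting group and never activates the Z-acyl carbon.
2. Diol 11 ⇒ acid 10. Its C2–CH2(allyl) bond, the C2 configuration and the E-styrene ⇒ Ireland–Claisen rearrangement of ester 6, run through the bis-silylated ketene acetal derived from the chelated dianion.
3. Enabling feature: the array O–CH2–CH–CH2–CH=CH–Ar. The acyloxy-bearing CH2 (a carboxyl carbon at a higher oxidation level) lies γ,δ to the E-styryl double bond, whose outer carbon carries a 3,4-dimethoxyphenyl ring (a latent benzylic allylic C–O). The neighbouring benzylic carbinol supplies the chelating β-oxygen.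
4. Ester 6 ⇒ transfer hydrogenation of β-keto ester 5 ⇐ commercial ethyl aroylacetate 4 + (S)-allylic alcohol 3 (veratraldehyde, vinyl Grignard, lipase resolution). Acid 16 ⇐ but-2-yn-1-ol by trans-hydrostannation and methoxycarbonylation.
5. Rings: none is formed. Both dimethoxyphenyl rings are bought, and the only cyclic array is the six-membered chair transition state of the key step.

Key step: step 5

Remark on the chemistry: the dilithium dianion of a β-hydroxy ester is taken to be the internally chelated enolate with the β-carbon syn to OLi, as in Fráter–Seebach alkylations.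

**Route**

Step 1
Reactants: 1 3,4-dimethoxybenzaldehyde
Product: 2 (±)-1-(3,4-dimethoxyphenyl)prop-2-en-1-ol
Conditions: CH2=CHMgBr (1.2 equiv), THF, −20 → 0 °C; sat. aq. NH4Cl; Et3N-deactivated silica
Reagents that add atoms: vinylmagnesium bromide, C=C[Mg]Br
Why: Grignard 1,2-addition to the aldehyde gives the racemic allylic alcohol, which step 2 resolves.

Step 2
Reactants: 2 (±)-1-(3,4-dimethoxyphenyl)prop-2-en-1-ol
Product: 3 (S)-1-(3,4-dimethoxyphenyl)prop-2-en-1-ol
Conditions: immobilised Candida antarctica lipase B, vinyl acetate (3 equiv), MTBE, 30 °C, run slightly past half conversion; separation from the acetate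
Reagents that add atoms: none
Why: In this lipase-catalysed kinetic resolution by transesterification, the enzyme should acylate the (R)-enantiomer of an aryl vinyl carbinol (aryl as the large group), so the (S)-alcohol should remain and is separated from the (R)-acetate.

Step 3
Reactants: 3 (S)-1-(3,4-dimethoxyphenyl)prop-2-en-1-ol; 4 ethyl 3-(3,4-dimethoxyphenyl)-3-oxopropanoate
Product: 5 (S)-1-(3,4-dimethoxyphenyl)prop-2-en-1-yl 3-(3,4-dimethoxyphenyl)-3-oxopropanoate
Conditions: 4 (1.5 equiv), DMAP (0.3 equiv), 4 Å MS, toluene, 100 °C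
Reagents that add atoms: none
Why: DMAP-catalysed transesterification of a β-keto ester (acylketene pathway) runs under neutral to basic conditions that should not ionise the electron-rich allylic alcohol, and only its O–H bond reacts, so the carbinol configuration is kept.

Step 4
Reactants: 5 (S)-1-(3,4-dimethoxyphenyl)prop-2-en-1-yl 3-(3,4-dimethoxyphenyl)-3-oxopropanoate
Product: 6 (S)-1-(3,4-dimethoxyphenyl)prop-2-en-1-yl (S)-3-(3,4-dimethoxyphenyl)-3-hydroxypropanoate
Conditions: RuCl[(S,S)-TsDPEN](p-cymene) (1 mol%), HCO2H–Et3N (1:1), DMF, 30 °C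
Reagents that add atoms: none
Why: Noyori–Ikariya asymmetric transfer hydrogenation of the aryl ketone is catalyst-controlled; the (S,S)-ligand should give the (S)-benzylic alcohol in the same sense as for acetophenone, and the vinyl group and ester should be untouched in the amine-rich formate medium.

Step 5
Reactants: 6 (S)-1-(3,4-dimethoxyphenyl)prop-2-en-1-yl (S)-3-(3,4-dimethoxyphenyl)-3-hydroxypropanoate
Product: 10 (2S,4E)-5-(3,4-dimethoxyphenyl)-2-[(S)-(3,4-dimethoxyphenyl)(hydroxy)methyl]pent-4-enoic acid, via chelated dilithium dianion 7 (not isolated), via bis(trimethylsilyl) ketene acetal 8 (not isolated), via rearranged trimethylsilyl ester 9 (not isolated)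
Conditions: LDA (2.3 equiv), THF, −78 °C; Me3SiCl/Et3N (4 equiv), −78 → 40 °C; aq. citric acid (pH 4), 0 °C
Reagents that add atoms: none
Why: Two equivalents of LDA should give the internally chelated dianion 7, in which the β-oxygen is an alkoxide (no β-elimination) and the enolate geometry is fixed with C3 syn to OLi; silylation of both oxygens freezes that geometry in ketene acetal 8, which on warming undergoes the [3,3] shift that makes the C2–CH2 σ-bond, breaks the allylic C–O bond and leaves silyl ester 9, hydrolysed to 10 on mild work-up. The closest known reaction type is the Ireland–Claisen rearrangement of secondary allylic esters with 1,3-chirality transfer, entered here through the dianion of a β-hydroxy ester. No ring is closed; the only cyclic array is the six-membered chair transition state, in which the aryl group of the allylic carbinol and C3 are both equatorial. The new C2 centre is set by the (S)-carbinol carbon, which in this chair delivers the CH2 terminus to the face that becomes (2S), and C3 reinforces it: once silylation has broken the chelate, A(1,3) strain against the cis OSiMe3 group puts the C3–H bond in the ketene acetal plane and the allyl terminus enters anti to the C3 aryl ring, which is the same face and gives the 2,3-syn pair. The equatorial aryl group on the carbinol carbon should give the E-styrene. The step needs facial control at C2 and must avoid retro-aldol of the aldolate; the first is secured by the matched carbinol and C3 configurations and by silylating before warming (the lithium chelate itself would favour the anti isomer), the second by keeping the dianion at −78 °C.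

Step 6
Reactants: 10 (2S,4E)-5-(3,4-dimethoxyphenyl)-2-[(S)-(3,4-dimethoxyphenyl)(hydroxy)methyl]pent-4-enoic acid
Product: 11 (1S,2R)-1-(3,4-dimethoxyphenyl)-2-[(E)-3-(3,4-dimethoxyphenyl)prop-2-en-1-yl]propane-1,3-diol
Conditions: LiAlH4 (3 equiv), THF, 0 → 40 °C; H2O/aq. NaOH work-up
Reagents that add atoms: none
Why: Hydride reduction of the carboxylic acid to the primary alcohol leaves the styrene and both stereocentres untouched (the C2 descriptor changes only because the priorities change).

Step 7
Reactants: 11 (1S,2R)-1-(3,4-dimethoxyphenyl)-2-[(E)-3-(3,4-dimethoxyphenyl)prop-2-en-1-yl]propane-1,3-diol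
Product: 12 (2R,3S)-2-[(E)-3-(3,4-dimethoxyphenyl)prop-2-en-1-yl]-3-(3,4-dimethoxyphenyl)-3-hydroxypropyl 4-methylbenzenesulfonate
Conditions: TsCl (1.1 equiv), Et3N (1.5 equiv), Me3N·HCl (10 mol%), CH2Cl2, 0 °C
Reagents that add atoms: p-toluenesulfonyl chloride, Cc1ccc(cc1)S(Cl)(=O)=O
Why: Sulfonylation at 0 °C with a slight excess of reagent should be selective for the primary hydroxyl over the hindered secondary benzylic one.

Step 8
Reactants: 13 but-2-yn-1-ol
Product: 14 (Z)-2-(tributylstannyl)but-2-en-1-ol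
Conditions: Bu3SnH (1.1 equiv), [Cp*RuCl]4 (1.5 mol%), CH2Cl2, rt
Reagents that add atoms: tributyltin hydride, CCCC[SnH](CCCC)CCCC
Why: In the ruthenium-catalysed hydroxyl-directed trans-hydrostannation, the OH···Cl–Ru hydrogen bond steers tin to the alkyne carbon next to the CH2OH group, and trans addition places tin cis to the methyl group.

Step 9
Reactants: 14 (Z)-2-(tributylstannyl)but-2-en-1-ol
Product: 15 methyl (Z)-2-(hydroxymethyl)but-2-enoate
Conditions: Pd(OAc)2 (5 mol%), Ph3As (10 mol%), 1,4-benzoquinone (1.5 equiv), CF3CO2H (1.2 equiv), CO (1 atm), MeOH, rt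
Reagents that add atoms: carbon monoxide, [C-]#[O+]; methanol, CO
Why: Palladium-catalysed oxidative methoxycarbonylation of the alkenylstannane (transmetalation to a Pd–CO2Me species, reductive elimination, reoxidation by benzoquinone) replaces tin with retention, so the methyl group ends cis to the ester.

Step 10
Reactants: 15 methyl (Z)-2-(hydroxymethyl)but-2-enoate
Product: 16 (Z)-2-(hydroxymethyl)but-2-enoic acid
Conditions: LiOH·H2O (2 equiv), THF/H2O (3:1), 0 °C → rt; 1 M HCl to pH 3
Reagents that add atoms: lithium hydroxide (delivers the new carboxyl oxygen), [Li+].[OH-]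
Why: Saponification by acyl substitution at 0 °C to rt should not involve reversible conjugate addition, so the Z geometry is kept.

Step 11
Reactants: 12 (2R,3S)-2-[(E)-3-(3,4-dimethoxyphenyl)prop-2-en-1-yl]-3-(3,4-dimethoxyphenyl)-3-hydroxypropyl 4-methylbenzenesulfonate; 16 (Z)-2-(hydroxymethyl)but-2-enoic acid
Product: 17 (2R,3S)-2-[(E)-3-(3,4-dimethoxyphenyl)prop-2-en-1-yl]-3-(3,4-dimethoxyphenyl)-3-hydroxypropyl (Z)-2-(hydroxymethyl)but-2-enoate
Conditions: 16 (1.5 equiv), Cs2CO3 (0.75 equiv), DMF, rt; then 12, 50 °C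
Reagents that add atoms: none
Why: SN2 O-alkylation of the caesium carboxylate by the primary tosylate uses the carboxylate as the only strong nucleophile (the neutral hydroxyls do not compete), never activates the acyl carbon, so the Z-alkene cannot isomerise, and forms the C–O bond at CH2, leaving both stereocentres untouched.

**Compound list**
1 | 3,4-dimethoxybenzaldehyde | COc1ccc(C=O)cc1OC | starting material
2 | (±)-1-(3,4-dimethoxyphenyl)prop-2-en-1-ol | C=CC(O)c1ccc(OC)c(OC)c1 | intermediate
3 | (S)-1-(3,4-dimethoxyphenyl)prop-2-en-1-ol | C=C[C@H](O)c1ccc(OC)c(OC)c1 | intermediate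
4 | ethyl 3-(3,4-dimethoxyphenyl)-3-oxopropanoate | CCOC(=O)CC(=O)c1ccc(OC)c(OC)c1 | starting material
5 | (S)-1-(3,4-dimethoxyphenyl)prop-2-en-1-yl 3-(3,4-dimethoxyphenyl)-3-oxopropanoate | C=C[C@H](OC(=O)CC(=O)c1ccc(OC)c(OC)c1)c1ccc(OC)c(OC)c1 | intermediate
6 | (S)-1-(3,4-dimethoxyphenyl)prop-2-en-1-yl (S)-3-(3,4-dimethoxyphenyl)-3-hydroxypropanoate | C=C[C@H](OC(=O)C[C@H](O)c1ccc(OC)c(OC)c1)c1ccc(OC)c(OC)c1 | intermediate
7 | dilithium alkoxide–enolate of 6 (chelated, C3 syn to OLi) | C=C[C@H](O/C([O-])=C/[C@H]([O-])c1ccc(OC)c(OC)c1)c1ccc(OC)c(OC)c1.[Li+].[Li+] | intermediate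
8 | (Z)-ketene (S)-1-arylallyl trimethylsilyl acetal of the (S)-3-aryl-3-(trimethylsilyloxy)propanoate (C3 cis to OSiMe3) | C=C[C@H](O/C(O[Si](C)(C)C)=C/[C@H](O[Si](C)(C)C)c1ccc(OC)c(OC)c1)c1ccc(OC)c(OC)c1 | intermediate
9 | trimethylsilyl (2S,4E)-5-(3,4-dimethoxyphenyl)-2-[(S)-(3,4-dimethoxyphenyl)(trimethylsilyloxy)methyl]pent-4-enoate | C[Si](C)(C)OC(=O)[C@@H](C/C=C/c1ccc(OC)c(OC)c1)[C@H](O[Si](C)(C)C)c1ccc(OC)c(OC)c1 | intermediate
10 | (2S,4E)-5-(3,4-dimethoxyphenyl)-2-[(S)-(3,4-dimethoxyphenyl)(hydroxy)methyl]pent-4-enoic acid | OC(=O)[C@@H](C/C=C/c1ccc(OC)c(OC)c1)[C@H](O)c1ccc(OC)c(OC)c1 | intermediate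
11 | (1S,2R)-1-(3,4-dimethoxyphenyl)-2-[(E)-3-(3,4-dimethoxyphenyl)prop-2-en-1-yl]propane-1,3-diol | OC[C@@H](C/C=C/c1ccc(OC)c(OC)c1)[C@H](O)c1ccc(OC)c(OC)c1 | intermediate
12 | (2R,3S)-2-[(E)-3-(3,4-dimethoxyphenyl)prop-2-en-1-yl]-3-(3,4-dimethoxyphenyl)-3-hydroxypropyl 4-methylbenzenesulfonate | Cc1ccc(cc1)S(=O)(=O)OC[C@@H](C/C=C/c1ccc(OC)c(OC)c1)[C@H](O)c1ccc(OC)c(OC)c1 | intermediate
13 | but-2-yn-1-ol | CC#CCO | starting material
14 | (Z)-2-(tributylstannyl)but-2-en-1-ol | C/C=C(/CO)[Sn](CCCC)(CCCC)CCCC | intermediate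
15 | methyl (Z)-2-(hydroxymethyl)but-2-enoate | C/C=C(/CO)C(=O)OC | intermediate
16 | (Z)-2-(hydroxymethyl)but-2-enoic acid | C/C=C(/CO)C(=O)O | intermediate
17 | (2R,3S)-2-[(E)-3-(3,4-dimethoxyphenyl)prop-2-en-1-yl]-3-(3,4-dimethoxyphenyl)-3-hydroxypropyl (Z)-2-(hydroxymethyl)but-2-enoate | C/C=C(/CO)C(=O)OC[C@@H](C/C=C/c1ccc(OC)c(OC)c1)[C@H](O)c1ccc(OC)c(OC)c1 | target

**Step count and risks**
Total step count: 11. Longest linear sequence: 8 steps (steps 1, 2, 3, 4, 5, 6, 7, 11).

Steps most likely to fail:

1. Step 5. Facial control at C2 may erode, through a competing boat or axial-aryl chair or through incomplete silylation that lets the lithium chelate rearrange toward the anti isomer. Retro-aldol of the aldolate may also scramble C3. The fallback sets out from 5 and keeps the same C–C bond formation but moves stereocontrol to a dynamic reduction. Treatment of 5 with LDA (2.2 equiv, THF, −78 °C → rt) should bring about the dianionic Carroll-type [3,3] rearrangement without decarboxylation to give the configurationally labile β-keto acid (E)-2-(3,4-dimethoxybenzoyl)-5-(3,4-dimethoxyphenyl)pent-4-enoic acid F1. Cold esterification with TMSCHN2 should give its methyl ester F2. A syn-selective dynamic kinetic reduction (Ru–TsDPEN transfer hydrogenation with racemisation at C2, or a ketoreductase chosen for the syn isomer) should then give methyl (2S,4E)-5-(3,4-dimethoxyphenyl)-2-[(S)-(3,4-dimethoxyphenyl)(hydroxy)methyl]pent-4-enoate F3. LiAlH4 reduction returns to the route at 11.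

2. Step 4. The electron-rich allylic ester may ionise in the formate medium (solvolysis or 1,3-transposition), or reduction of the electron-rich aryl ketone may be slow. The fallback sets out from 4 and reduces before the sensitive ester is made. The same transfer hydrogenation on 4 should give ethyl (S)-3-(3,4-dimethoxyphenyl)-3-hydroxypropanoate F4. TESCl/imidazole should give ethyl (S)-3-(3,4-dimethoxyphenyl)-3-(triethylsilyloxy)propanoate F5, and LiOH the acid (S)-3-(3,4-dimethoxyphenyl)-3-(triethylsilyloxy)propanoic acid F6. EDC/DMAP coupling with 3 should give (S)-1-(3,4-dimethoxyphenyl)prop-2-en-1-yl (S)-3-(3,4-dimethoxyphenyl)-3-(triethylsilyloxy)propanoate F7. Buffered HF·pyridine returns to the route at 6.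

3. Step 11. Substitution at the β-branched primary carbon may be slow, leaving time for intramolecular displacement by the benzylic hydroxyl (oxetane formation) or for 1,3-acyl migration in the product. The fallback sets out from 15 and 11 and uses acylation instead of alkylation. TBSCl/imidazole on 15 should give methyl (Z)-2-[(tert-butyldimethylsilyloxy)methyl]but-2-enoate F8, and LiOH the acid (Z)-2-[(tert-butyldimethylsilyloxy)methyl]but-2-enoic acid F9. 2,4,6-Trichlorobenzoyl chloride/Et3N should give the mixed anhydride (Z)-2-[(tert-butyldimethylsilyloxy)methyl]but-2-enoic 2,4,6-trichlorobenzoic anhydride F10. This should acylate the primary hydroxyl of 11 in toluene without DMAP (to avoid Z/E isomerisation) to give the silyl ether (2R,3S)-2-[(E)-3-(3,4-dimethoxyphenyl)prop-2-en-1-yl]-3-(3,4-dimethoxyphenyl)-3-hydroxypropyl (Z)-2-[(tert-butyldimethylsilyloxy)methyl]but-2-enoate F11. HF·pyridine/pyridine returns to the route at 17.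

Further compounds
F1 | step 5 | (E)-2-(3,4-dimethoxybenzoyl)-5-(3,4-dimethoxyphenyl)pent-4-enoic acid (racemic) | OC(=O)C(C/C=C/c1ccc(OC)c(OC)c1)C(=O)c1ccc(OC)c(OC)c1
F2 | step 5 | methyl (E)-2-(3,4-dimethoxybenzoyl)-5-(3,4-dimethoxyphenyl)pent-4-enoate (racemic) | COC(=O)C(C/C=C/c1ccc(OC)c(OC)c1)C(=O)c1ccc(OC)c(OC)c1
F3 | step 5 | methyl (2S,4E)-5-(3,4-dimethoxyphenyl)-2-[(S)-(3,4-dimethoxyphenyl)(hydroxy)methyl]pent-4-enoate | COC(=O)[C@@H](C/C=C/c1ccc(OC)c(OC)c1)[C@H](O)c1ccc(OC)c(OC)c1
F4 | step 4 | ethyl (S)-3-(3,4-dimethoxyphenyl)-3-hydroxypropanoate | CCOC(=O)C[C@H](O)c1ccc(OC)c(OC)c1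
F5 | step 4 | ethyl (S)-3-(3,4-dimethoxyphenyl)-3-(triethylsilyloxy)propanoate | CCOC(=O)C[C@H](O[Si](CC)(CC)CC)c1ccc(OC)c(OC)c1
F6 | step 4 | (S)-3-(3,4-dimethoxyphenyl)-3-(triethylsilyloxy)propanoic acid | OC(=O)C[C@H](O[Si](CC)(CC)CC)c1ccc(OC)c(OC)c1
F7 | step 4 | (S)-1-(3,4-dimethoxyphenyl)prop-2-en-1-yl (S)-3-(3,4-dimethoxyphenyl)-3-(triethylsilyloxy)propanoate | C=C[C@H](OC(=O)C[C@H](O[Si](CC)(CC)CC)c1ccc(OC)c(OC)c1)c1ccc(OC)c(OC)c1
F8 | step 11 | methyl (Z)-2-[(tert-butyldimethylsilyloxy)methyl]but-2-enoate | C/C=C(/CO[Si](C)(C)C(C)(C)C)C(=O)OC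
F9 | step 11 | (Z)-2-[(tert-butyldimethylsilyloxy)methyl]but-2-enoic acid | C/C=C(/CO[Si](C)(C)C(C)(C)C)C(=O)O
F10 | step 11 | (Z)-2-[(tert-butyldimethylsilyloxy)methyl]but-2-enoic 2,4,6-trichlorobenzoic anhydride | C/C=C(/CO[Si](C)(C)C(C)(C)C)C(=O)OC(=O)c1c(Cl)cc(Cl)cc1Cl
F11 | step 11 | (2R,3S)-2-[(E)-3-(3,4-dimethoxyphenyl)prop-2-en-1-yl]-3-(3,4-dimethoxyphenyl)-3-hydroxypropyl (Z)-2-[(tert-butyldimethylsilyloxy)methyl]but-2-enoate | C/C=C(/CO[Si](C)(C)C(C)(C)C)C(=O)OC[C@@H](C/C=C/c1ccc(OC)c(OC)c1)[C@H](O)c1ccc(OC)c(OC)c1
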